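**Plan**

1. Retrosynthesis: the gallate ester C–O bond is cut. Both 2,3-cis carbinols go back, through the C3 ketones, to 2,3-trans carbinols. In ring C of each flavan unit O1–C2 is cut and O1 is re-joined to C3, which contracts each pyran ring to the furan ring of a 2-[aryl(hydroxy)methyl]-2,3-dihydrobenzofuran. The two C2–C3 bonds (flavan numbering) are cut to a biaryl-2,2'-dicarbaldehyde and a 2-lithiobenzofuran, and the biaryl bond to an aryl bromide.
2. Forward: biaryl by Ullmann coupling → both ring-A units enter as aromatic benzofurans → the furan rings are dearomatised by asymmetric hydrogenation → both five-membered O-rings are enlarged to the six-membered rings C in one operation → C3 is inverted by oxidation and reduction → one gallate is attached → all benzyl ethers are removed.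
3. Feature used: in ring C the ether oxygen O1 and the 3-oxygen sit on the neighbouring atoms C2 and C3, and C2 is benzylic to ring B. With a leaving group on C2, O1 (bound to C3 in the five-membered ring) can bridge C3 and C2 as an oxiranium ion and end on C2 while an oxygen nucleophile enters at C3.
4. Stereochemistry: the hydrogenation catalyst sets the ring carbon next to O1 (R). The ring expansion turns it with inversion into C3 (S) and sets C2 (R) trans to it from either carbinol epimer. LiBH(s-Bu)3 then reduces the C3 ketone under control of C2 to the cis (2R,3R) carbinol.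
5. Remark: the target SMILES leaves the biaryl axis open. The axis forms without control in step 2, all SMILES below carry no axis descriptor, and the two atropisomeric diastereomers are separated at compound 15; the (R)-axis isomer (that of natural theasinensin B) is carried on.

Key step: step 7

**Route**

Step 1
Reactants: 1 3,4,5-tris(benzyloxy)benzaldehyde
Product: 2 2-bromo-3,4,5-tris(benzyloxy)benzaldehyde
Conditions: NBS, MeCN, 0 °C → rt
Reagents that add atoms: N-bromosuccinimide, O=C1CCC(=O)N1Br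
Why: electrophilic aromatic bromination, in which the two free ring positions are equivalent and each is activated by an ortho and a para benzyloxy group, so a single monobromide should form.

Step 2
Reactants: 2 2-bromo-3,4,5-tris(benzyloxy)benzaldehyde (two molecules)
Product: 3 4,4',5,5',6,6'-hexakis(benzyloxy)biphenyl-2,2'-dicarbaldehyde (racemic axis)
Conditions: Cu powder (activated), DMF, 140 °C
Reagents that add atoms: none
Why: Ullmann reductive homocoupling of an ortho-formyl aryl bromide, which should give the tetra-ortho-substituted biaryl with a configurationally fixed but uncontrolled axis.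

Step 3
Reactants: 4 4,6-dihydroxybenzofuran-3(2H)-one
Product: 5 4,6-bis(benzyloxy)benzofuran-3(2H)-one
Conditions: BnBr, K2CO3, DMF, 60 °C
Reagents that add atoms: benzyl bromide, BrCc1ccccc1
Why: Williamson ether synthesis on both phenols, the carbonate base being too weak to favour C-alkylation next to the ketone.

Step 4
Reactants: 5 4,6-bis(benzyloxy)benzofuran-3(2H)-one
Product: 7 4,6-bis(benzyloxy)benzofuran, via dihydrobenzofuran-3-ol 6 (not isolated)
Conditions: NaBH4, THF–MeOH, 0 °C → rt; aq HCl; then TsOH·H2O (cat.), toluene, 40 °C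
Reagents that add atoms: none
Why: hydride reduction of the ketone followed by acid-catalysed E1 dehydration of the benzylic alcohol, driven by aromatisation to the benzofuran.

Step 5
Reactants: 7 4,6-bis(benzyloxy)benzofuran (2.4 equiv); 3 4,4',5,5',6,6'-hexakis(benzyloxy)biphenyl-2,2'-dicarbaldehyde
Product: 9 [4,4',5,5',6,6'-hexakis(benzyloxy)biphenyl-2,2'-diyl]bis{[4,6-bis(benzyloxy)benzofuran-2-yl]methanol} (carbinol epimers), via 2-lithiobenzofuran 8 (not isolated)
Conditions: n-BuLi, THF, −78 °C; then 3, −78 → −20 °C; H2O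
Reagents that add atoms: none
Why: C2-lithiation of the benzofuran (its most acidic C–H, next to the ring oxygen) and 1,2-addition of the aryllithium to both aldehydes, the carbinol centres being formed without control because they are planarised in step 7.

Step 6
Reactants: 9 bis(benzofuran-2-yl carbinol)
Product: 10 [4,4',5,5',6,6'-hexakis(benzyloxy)biphenyl-2,2'-diyl]bis{[(2R)-4,6-bis(benzyloxy)-2,3-dihydrobenzofuran-2-yl]methanol} (carbinol epimers)
Conditions: H2 (60 bar), Ru(cod)(2-methylallyl)2, 1,3-bis[1-(1-naphthyl)ethyl]imidazolinium tetrafluoroborate (SINpEt·HBF4, the enantiomer that gives the 2R ring), KOtBu, toluene–hexane, 40 °C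
Reagents that add atoms: none
Why: Ru–NHC-catalysed asymmetric hydrogenation of 2-substituted benzofurans, which dearomatises only the furan ring and in which the chiral ligand chooses the face of each C2=C3 bond and so sets C2 (R).

Step 7
Reactants: 10 bis[(2R)-2,3-dihydrobenzofuran-2-yl carbinol]
Product: 13 (2R,2'R,3S,3'S)-2,2'-[4,4',5,5',6,6'-hexakis(benzyloxy)biphenyl-2,2'-diyl]bis[5,7-bis(benzyloxy)chroman-3-ol] (2,3-trans in both rings), via bis(trifluoroacetate) 11 (not isolated), via flavan-3-yl bis(trifluoroacetate) 12 (not isolated)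
Conditions: (CF3CO)2O, 2,6-lutidine, CH2Cl2, −40 °C; then (CF3)2CHOH, −20 °C → rt; aqueous wash; K2CO3 (cat.), MeOH, 0 °C
Reagents that add atoms: trifluoroacetic anhydride, O=C(OC(=O)C(F)(F)F)C(F)(F)F (its trifluoroacetate supplies the oxygen at C3)
Why: Proposed new method: each benzylic trifluoroacetate of 11 should ionise reversibly in (CF3)2CHOH, the ring oxygen O1 (still bound to the ring carbon that becomes C3) should close on the benzylic carbon (3-exo-tet) to a bicyclic oxiranium ion, and trifluoroacetate should open this ion anti at the ring carbon, so that O1 moves from C3 to C2 and each five-membered dihydrofuran ring becomes a six-membered ring C (two-fold 1,2-oxygen shift). The closest known reaction types are the Zn(OAc)2/AcOH ring expansion of 2-(1-sulfonyloxyalkyl)tetrahydrofurans to 3-acetoxytetrahydropyrans, the (CF3CO)2O-induced ring expansion of α-aryl prolinols to 2-aryl-3-hydroxypiperidines through aziridinium ions and the acid-induced change of 2-(2-hydroxypropan-2-yl)-2,3-dihydrobenzofurans into 2,2-dimethylchroman-3-ols, while the reverse contraction is the known fate of flavan-3-yl sulfonates. The step needs opening of the oxiranium at the ring carbon and not at the benzylic carbon, which is sought through reversibility: attack at the benzylic carbon only returns a five-ring ester that ionises again, whereas the secondary flavan-3-yl trifluoroacetate 12 should not ionise in the buffered medium and should collect. C3 arises with inversion of the (R) centre set in step 6 and becomes (S), and C2 is set in the oxiranium, which should prefer ring B exo (trans to C4) and so give the 2,3-trans (2R,3S) ring from either carbinol epimer. Low temperature and the lutidinium buffer are meant to hold back the 1,2-hydride shift and proton loss that would aromatise the cation to a 2-benzylbenzofuran.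

Step 8
Reactants: 13 bis[(2R,3S)-chroman-3-ol]
Product: 14 (2R,2'R)-2,2'-[4,4',5,5',6,6'-hexakis(benzyloxy)biphenyl-2,2'-diyl]bis[5,7-bis(benzyloxy)chroman-3-one]
Conditions: Dess–Martin periodinane, CH2Cl2 (water-saturated), rt
Reagents that add atoms: none
Why: Dess–Martin oxidation of the secondary alcohols under non-basic conditions, which should leave the C2 centre next to each new ketone unepimerised, as for benzyl-protected catechin-type flavan-3-ols.

Step 9
Reactants: 14 bis[(2R)-chroman-3-one]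
Product: 15 (2R,2'R,3R,3'R)-2,2'-[4,4',5,5',6,6'-hexakis(benzyloxy)biphenyl-2,2'-diyl]bis[5,7-bis(benzyloxy)chroman-3-ol] (2,3-cis in both rings; (R)-axis isomer after separation)
Conditions: LiBH(s-Bu)3, THF, −78 °C; H2O; chromatography on silica gel
Reagents that add atoms: none
Why: substrate-controlled ketone reduction in which the bulky borohydride should attack along the equatorial trajectory, placing the new 3-OH axial and cis to the equatorial ring B at C2 (C2 controls C3, 2R,3R), after which the two atropisomeric diastereomers are separated.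

Step 10
Reactants: 15 bis[(2R,3R)-chroman-3-ol]; 16 3,4,5-tris(benzyloxy)benzoic acid (1.0 equiv)
Product: 17 mono[3,4,5-tris(benzyloxy)benzoate] of 15 (trideca-O-benzyl theasinensin B)
Conditions: DCC, DMAP, CH2Cl2, 0 °C → rt
Reagents that add atoms: none
Why: Steglich esterification of one of the two homotopic 3-hydroxyls of the C2-symmetric diol, so that any single acylation gives the same mono-ester, with unreacted diol and diester separated and the diol recycled.

Step 11
Reactants: 17 trideca-O-benzyl theasinensin B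
Product: 18 theasinensin B
Conditions: H2 (1 atm), Pd(OH)2/C, THF–MeOH, rt
Reagents that add atoms: none
Why: catalytic hydrogenolysis of all thirteen benzyl ethers, which should leave the gallate ester, the ring C ether bonds and the stereocentres untouched.

**Compound list**

1 | 3,4,5-tris(benzyloxy)benzaldehyde | O=Cc1cc(OCc2ccccc2)c(OCc2ccccc2)c(OCc2ccccc2)c1 | starting material
2 | 2-bromo-3,4,5-tris(benzyloxy)benzaldehyde | O=Cc1cc(OCc2ccccc2)c(OCc2ccccc2)c(OCc2ccccc2)c1Br | intermediate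
3 | 4,4',5,5',6,6'-hexakis(benzyloxy)biphenyl-2,2'-dicarbaldehyde (racemic axis) | O=Cc1cc(OCc2ccccc2)c(OCc2ccccc2)c(OCc2ccccc2)c1-c1c(C=O)cc(OCc2ccccc2)c(OCc2ccccc2)c1OCc1ccccc1 | intermediate
4 | 4,6-dihydroxybenzofuran-3(2H)-one | O=C1COc2cc(O)cc(O)c21 | starting material
5 | 4,6-bis(benzyloxy)benzofuran-3(2H)-one | O=C1COc2cc(OCc3ccccc3)cc(OCc3ccccc3)c21 | intermediate
6 | 4,6-bis(benzyloxy)-2,3-dihydrobenzofuran-3-ol (racemic, not isolated) | OC1COc2cc(OCc3ccccc3)cc(OCc3ccccc3)c21 | intermediate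
7 | 4,6-bis(benzyloxy)benzofuran | c1cc2c(OCc3ccccc3)cc(OCc3ccccc3)cc2o1 | intermediate
8 | 4,6-bis(benzyloxy)-2-lithiobenzofuran (not isolated) | [Li]c1cc2c(OCc3ccccc3)cc(OCc3ccccc3)cc2o1 | intermediate
9 | [4,4',5,5',6,6'-hexakis(benzyloxy)biphenyl-2,2'-diyl]bis{[4,6-bis(benzyloxy)benzofuran-2-yl]methanol} (carbinol epimers) | c1(C(O)c2cc3c(OCc4ccccc4)cc(OCc4ccccc4)cc3o2)cc(OCc2ccccc2)c(OCc2ccccc2)c(OCc2ccccc2)c1-c1c(C(O)c2cc3c(OCc4ccccc4)cc(OCc4ccccc4)cc3o2)cc(OCc2ccccc2)c(OCc2ccccc2)c1OCc1ccccc1 | intermediate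
10 | [4,4',5,5',6,6'-hexakis(benzyloxy)biphenyl-2,2'-diyl]bis{[(2R)-4,6-bis(benzyloxy)-2,3-dihydrobenzofuran-2-yl]methanol} (carbinol epimers) | c1(C(O)[C@H]2Cc3c(OCc4ccccc4)cc(OCc4ccccc4)cc3O2)cc(OCc2ccccc2)c(OCc2ccccc2)c(OCc2ccccc2)c1-c1c(C(O)[C@H]2Cc3c(OCc4ccccc4)cc(OCc4ccccc4)cc3O2)cc(OCc2ccccc2)c(OCc2ccccc2)c1OCc1ccccc1 | intermediate
11 | bis(trifluoroacetate) of 10 (not isolated) | c1(C(OC(=O)C(F)(F)F)[C@H]2Cc3c(OCc4ccccc4)cc(OCc4ccccc4)cc3O2)cc(OCc2ccccc2)c(OCc2ccccc2)c(OCc2ccccc2)c1-c1c(C(OC(=O)C(F)(F)F)[C@H]2Cc3c(OCc4ccccc4)cc(OCc4ccccc4)cc3O2)cc(OCc2ccccc2)c(OCc2ccccc2)c1OCc1ccccc1 | intermediate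
12 | bis(3-O-trifluoroacetate) of 13, (2R,3S) in both rings (not isolated) | c1([C@H]2Oc3cc(OCc4ccccc4)cc(OCc4ccccc4)c3C[C@@H]2OC(=O)C(F)(F)F)cc(OCc2ccccc2)c(OCc2ccccc2)c(OCc2ccccc2)c1-c1c([C@H]2Oc3cc(OCc4ccccc4)cc(OCc4ccccc4)c3C[C@@H]2OC(=O)C(F)(F)F)cc(OCc2ccccc2)c(OCc2ccccc2)c1OCc1ccccc1 | intermediate
13 | (2R,2'R,3S,3'S)-2,2'-[4,4',5,5',6,6'-hexakis(benzyloxy)biphenyl-2,2'-diyl]bis[5,7-bis(benzyloxy)chroman-3-ol] | c1([C@H]2Oc3cc(OCc4ccccc4)cc(OCc4ccccc4)c3C[C@@H]2O)cc(OCc2ccccc2)c(OCc2ccccc2)c(OCc2ccccc2)c1-c1c([C@H]2Oc3cc(OCc4ccccc4)cc(OCc4ccccc4)c3C[C@@H]2O)cc(OCc2ccccc2)c(OCc2ccccc2)c1OCc1ccccc1 | intermediate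
14 | (2R,2'R)-2,2'-[4,4',5,5',6,6'-hexakis(benzyloxy)biphenyl-2,2'-diyl]bis[5,7-bis(benzyloxy)chroman-3-one] | c1([C@H]2Oc3cc(OCc4ccccc4)cc(OCc4ccccc4)c3CC2=O)cc(OCc2ccccc2)c(OCc2ccccc2)c(OCc2ccccc2)c1-c1c([C@H]2Oc3cc(OCc4ccccc4)cc(OCc4ccccc4)c3CC2=O)cc(OCc2ccccc2)c(OCc2ccccc2)c1OCc1ccccc1 | intermediate
15 | (2R,2'R,3R,3'R)-2,2'-[4,4',5,5',6,6'-hexakis(benzyloxy)biphenyl-2,2'-diyl]bis[5,7-bis(benzyloxy)chroman-3-ol] (deca-O-benzyl theasinensin C for the (R)-axis) | c1([C@H]2Oc3cc(OCc4ccccc4)cc(OCc4ccccc4)c3C[C@H]2O)cc(OCc2ccccc2)c(OCc2ccccc2)c(OCc2ccccc2)c1-c1c([C@H]2Oc3cc(OCc4ccccc4)cc(OCc4ccccc4)c3C[C@H]2O)cc(OCc2ccccc2)c(OCc2ccccc2)c1OCc1ccccc1 | intermediate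
16 | 3,4,5-tris(benzyloxy)benzoic acid | O=C(O)c1cc(OCc2ccccc2)c(OCc2ccccc2)c(OCc2ccccc2)c1 | starting material
17 | trideca-O-benzyl theasinensin B (mono-gallate of 15) | c1([C@H]2Oc3cc(OCc4ccccc4)cc(OCc4ccccc4)c3C[C@H]2OC(=O)c2cc(OCc3ccccc3)c(OCc3ccccc3)c(OCc3ccccc3)c2)cc(OCc2ccccc2)c(OCc2ccccc2)c(OCc2ccccc2)c1-c1c([C@H]2Oc3cc(OCc4ccccc4)cc(OCc4ccccc4)c3C[C@H]2O)cc(OCc2ccccc2)c(OCc2ccccc2)c1OCc1ccccc1 | intermediate
18 | theasinensin B | O=C(O[C@@H]1Cc2c(O)cc(O)cc2O[C@@H]1c1cc(O)c(O)c(O)c1-c1c([C@H]2Oc3cc(O)cc(O)c3C[C@H]2O)cc(O)c(O)c1O)c1cc(O)c(O)c(O)c1 | target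

**Step count**

Total steps: 11. Longest linear sequence: 9 steps (1 → 2 → 3 → 9 → 10 → 13 → 14 → 15 → 17 → 18; the branch from 4 is equally long).

**Steps most likely to fail**

1. Step 7 (Proposed new method). The ion pairs may keep returning to five-ring esters without the oxiranium ever being opened at the ring carbon. The benzylic cation may instead undergo 1,2-hydride shift or proton loss and aromatise to a 2-benzylbenzofuran. The benzyloxy oxygen of the neighbouring ring B may also capture the cation with loss of its benzyl group. The fallback uses known chemistry, sets out from 3 and comes back at 13. Compound 3 is taken to the silylated bis-epoxide F4 as laid out in the fallback to step 6 below (through F1, F2 and F3). Buffered desilylation (Bu4NF, AcOH, THF, 0 °C) should give the bis-phenol bis-epoxide F5. Camphorsulfonic acid (cat.) in CH2Cl2 at −20 °C should then bring about 6-endo opening of each epoxide at its benzylic carbon by the phenol with inversion. This gives the 2,3-trans (2R,3S) rings of 13 directly from the open chain, without any change of ring size.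

2. Step 6. The catalyst may not turn over at the hindered, electron-rich furan rings. The furfuryl-type C–OH bond may be hydrogenolysed. Facial control by the ligand may be eroded by the existing axis and carbinol centres. The fallback sets out from 3 and comes back at 10 (as a single carbinol epimer). CH2=CHMgBr (THF, −78 °C) adds to both aldehydes of 3 to give the bis(allylic alcohol) F1. Acid-catalysed Friedel–Crafts allylation of 3,5-bis(benzyloxy)phenol at the allyl terminus (H2SO4 on SiO2, CH2Cl2, rt) should give the bis[(E)-cinnamyl]phenol F2. TBSCl and imidazole in DMF give the bis(silyl ether) F3. Shi epoxidation with the L-series ketone catalyst (the enantiomer of the usual D-fructose-derived one), KHSO5, K2CO3, MeCN–H2O, 0 °C, should give the (S,S)-configured bis-epoxide F4. Bu4NF in THF then frees the phenoxides, which should open the epoxides 5-exo-tet at the non-benzylic carbon with inversion and so give the (2R)-dihydrobenzofuran rings of 10.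

3. Step 5. The alkoxide from the first addition may close on the neighbouring aldehyde to a seven-membered lactolate, so that the second addition stalls. Lithiation may also stray to ring A or to a benzylic CH2. The fallback sets out from 3 and comes back at 9. Pinnick oxidation (NaClO2, NaH2PO4, 2-methyl-2-butene, t-BuOH–H2O) gives the diacid F6. Coupling with MeNHOMe·HCl (EDC·HCl, DMAP, CH2Cl2) gives the bis(Weinreb amide) F7. Addition of 8 (from 7 and n-BuLi, THF, −78 °C) should stop at the chelated tetrahedral stage and give the bis-ketone F8 on work-up. NaBH4 (THF–MeOH, 0 °C) reduces both ketones to 9.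

**Further compounds**

F1 | step 6 | 1,1'-[4,4',5,5',6,6'-hexakis(benzyloxy)biphenyl-2,2'-diyl]bis(prop-2-en-1-ol) | c1(C(O)C=C)cc(OCc2ccccc2)c(OCc2ccccc2)c(OCc2ccccc2)c1-c1c(C(O)C=C)cc(OCc2ccccc2)c(OCc2ccccc2)c1OCc1ccccc1
F2 | step 6 | 2,2'-{[4,4',5,5',6,6'-hexakis(benzyloxy)biphenyl-2,2'-diyl]bis[(E)-prop-2-ene-3,1-diyl]}bis[3,5-bis(benzyloxy)phenol] | c1(/C=C/Cc2c(O)cc(OCc3ccccc3)cc2OCc2ccccc2)cc(OCc2ccccc2)c(OCc2ccccc2)c(OCc2ccccc2)c1-c1c(/C=C/Cc2c(O)cc(OCc3ccccc3)cc2OCc2ccccc2)cc(OCc2ccccc2)c(OCc2ccccc2)c1OCc1ccccc1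
F3 | step 6 | bis(tert-butyldimethylsilyl) ether of F2 | c1(/C=C/Cc2c(O[Si](C)(C)C(C)(C)C)cc(OCc3ccccc3)cc2OCc2ccccc2)cc(OCc2ccccc2)c(OCc2ccccc2)c(OCc2ccccc2)c1-c1c(/C=C/Cc2c(O[Si](C)(C)C(C)(C)C)cc(OCc3ccccc3)cc2OCc2ccccc2)cc(OCc2ccccc2)c(OCc2ccccc2)c1OCc1ccccc1
F4 | step 6 | bis[(2S,3S)-epoxide] of F3 | c1([C@@H]2O[C@H]2Cc3c(O[Si](C)(C)C(C)(C)C)cc(OCc4ccccc4)cc3OCc3ccccc3)cc(OCc2ccccc2)c(OCc2ccccc2)c(OCc2ccccc2)c1-c1c([C@@H]2O[C@H]2Cc3c(O[Si](C)(C)C(C)(C)C)cc(OCc4ccccc4)cc3OCc3ccccc3)cc(OCc2ccccc2)c(OCc2ccccc2)c1OCc1ccccc1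
F5 | step 7 | bis-phenol bis[(2S,3S)-epoxide] (desilylated F4) | c1([C@@H]2O[C@H]2Cc3c(O)cc(OCc4ccccc4)cc3OCc3ccccc3)cc(OCc2ccccc2)c(OCc2ccccc2)c(OCc2ccccc2)c1-c1c([C@@H]2O[C@H]2Cc3c(O)cc(OCc4ccccc4)cc3OCc3ccccc3)cc(OCc2ccccc2)c(OCc2ccccc2)c1OCc1ccccc1
F6 | step 5 | 4,4',5,5',6,6'-hexakis(benzyloxy)biphenyl-2,2'-dicarboxylic acid | c1(C(=O)O)cc(OCc2ccccc2)c(OCc2ccccc2)c(OCc2ccccc2)c1-c1c(C(=O)O)cc(OCc2ccccc2)c(OCc2ccccc2)c1OCc1ccccc1
F7 | step 5 | bis(N-methoxy-N-methylamide) of F6 | c1(C(=O)N(C)OC)cc(OCc2ccccc2)c(OCc2ccccc2)c(OCc2ccccc2)c1-c1c(C(=O)N(C)OC)cc(OCc2ccccc2)c(OCc2ccccc2)c1OCc1ccccc1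
F8 | step 5 | [4,4',5,5',6,6'-hexakis(benzyloxy)biphenyl-2,2'-diyl]bis{[4,6-bis(benzyloxy)benzofuran-2-yl]methanone} | c1(C(=O)c2cc3c(OCc4ccccc4)cc(OCc4ccccc4)cc3o2)cc(OCc2ccccc2)c(OCc2ccccc2)c(OCc2ccccc2)c1-c1c(C(=O)c2cc3c(OCc4ccccc4)cc(OCc4ccccc4)cc3o2)cc(OCc2ccccc2)c(OCc2ccccc2)c1OCc1ccccc1
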